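All runs are calculated from invented constants; scatter was added.

I began with the cold minute. Gamma and delta have the same charge and part only in the first 1.0 min, so the decision for the next run was whether to keep that minute in the recipe or charge delta directly. For that I needed its price in Pdt.

the same everywhere: Kat 0.2 mol%

| charge | Sbt | Sbt2 | temperature | remark | time |
|---|---|---|---|---|---|
| west | 0.050 M | 1 equiv | −5 °C | run made earlier |  |
| north-east | 0.050 M | 4 equiv | 10 °C | run made earlier |  |
| north | 0.075 M | 2 equiv | −5 °C | run made earlier |  |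
| alpha | 0.050 M | 2.00 equiv | 0 °C |  | 5.0 min |
| delta | 0.050 M | 2.00 equiv | 20 °C |  | 5.0 min |
| gamma | 0.050 M | 2.00 equiv |  | at 0 °C until 1.0 min, from then on at 20 °C | 5.0 min |

- west (time / min: Pdt / %, Sbt / %): 0.417: 0.6, 98.1; 1.33: 1.9, 96.0; 2.50: 3.4, 93.7; 4.00: 5.1, 90.3; 5.00: 6.5, 87.1
- north-east (time / min: Pdt / %, Sbt / %): 0.250: 1.0, 98.8; 0.833: 1.6, 95.3; 1.50: 4.2, 91.0; 2.50: 8.2, 84.4; 3.00: 10.6, 81.2
- north (time / min: Pdt / %, Sbt / %): 1.00: 1.0, 97.3; 2.00: 2.1, 94.7; 3.00: 4.1, 92.5; 4.00: 5.5, 90.0; 5.00: 5.9, 87.7

(scatter of a reading: 0.5 percentage points)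

- a reading or a percentage of Pdt counts all its forms, free or not
- a reading of Sbt is of its free form alone

- which flask leads in amount of Pdt, in percent of the Sbt charged ("all alike" within 1.5 percentage points) (alpha / delta / gamma / all alike)
- how much Pdt is there at the end, in percent of the Sbt charged: alpha
- how much Pdt is there at the end, in percent of the Sbt charged: delta
- how much Pdt is there at the end, in percent of the Sbt charged: gamma

I worked in fractions of the Sbt charged. Pdt in the west run rose in a straight line within the scatter (apparent zero order), so I took a slope as the last reading over its time, which gave 0.0130 min⁻¹. The north run, at the same temperature but with other charges, gave 0.0118 min⁻¹, and its last reading lay 0.6 percentage points from the west one, against a scatter of 0.5 points on each. I therefore assumed that this slope follows temperature. The north-east run gave 0.0353 min⁻¹ at 10 °C, but it differs from the west run in Sbt2 too, with 4 equiv against 1 equiv, and my reckoning set that difference aside.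

Taking the logarithm of the slope as straight in temperature, I got a cold line of 0.0181 min⁻¹ at 0 °C and a hot line of 0.0688 min⁻¹ at 20 °C.

Each end is then simple. Alpha lies on the cold line at 9.07% and delta on the hot line at 34.4%. Gamma is the two lines joined at the change, at 29.3%. The cost of the cold minute, the Pdt that gamma gives up against delta by spending that minute on the cold line, is the gap between the lines times the minute: 5.1 points. That is more than the margin of 1.5 points, so I struck the cold minute and chose delta.

The forecast put alpha at 9%, delta at 30% and gamma at 26%, the last two below my figures, and ended with “Delta leads”.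

Delta led with 38.6%, gamma gave 33.3% and alpha 8.69%. At 1.00 min gamma held 1.74% of Pdt, where my cold line gave 1.81%. Delta stood 4.2 points above my line and gamma 4.0 points above its own, but delta minus gamma came to 5.3 points against the cost of 5.1 points.

    Int2 → Kat + Pdt (k = 203 min⁻¹, Ea = 72.0 kJ mol⁻¹)
    Sbt + Kat ⇌ Int2 (K = 43.2 M⁻¹, k = 2250 M⁻¹ min⁻¹, Ea = 39.0 kJ mol⁻¹, ΔH = −25.0 kJ mol⁻¹)
    Sbt + Pdt ⇌ Int, settled at all times (K = 58.7 M⁻¹, ΔH = −53.0 kJ mol⁻¹)
    Sbt2 + Kat ⇌ Int3 (K = 21.0 M⁻¹, k = 2540 M⁻¹ min⁻¹, Ea = 45.0 kJ mol⁻¹, ΔH = 10.0 kJ mol⁻¹)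
    2 Sbt2 → Pdt2 (k = 1.06 M⁻¹ min⁻¹, Ea = 43.0 kJ mol⁻¹)
    Spx ⇌ Pdt, rate k6*(cs6 - [Pdt]) while solid is left; crystals form when [Pdt] > cs6 (solubility = 0.740 mM, k = 1.53 min⁻¹)
    Int3 → Kat + Sid (k = 324 min⁻¹, Ea = 74.0 kJ mol⁻¹)
    (constants at 20 °C)

For gamma read at 8.0 min, my hot line less the same cost gives 49.9%. Gamma held 52.1% of Pdt at that time, all its forms counted.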